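**Plan**

- Ring atoms are numbered C1 (CHOH), C2=C3, C4H2, C5 (C(OH)R), C6H2. The retrosynthesis first adds a di-tert-butylsilylene bridge across O1 and O5 (a 2,4-dioxa-3-silabicyclo[3.3.1]nonene that is not in the target), then cuts C3–C4 and C5–O together to give an acyclic 1,5-enyne silanol.
- The enyne is cut at C1–C6 (allylzinc plus silyl propynal), at the bond between the 2-methylidene unit and the chain (copper-catalysed allylic coupling) and at the Z alkene (Wittig).
- Forward: the side chain is made first, then the C4–C6 and C1–C3 pieces are added. The cyclohexene and the dioxasilinane ring arise together in one gold-catalysed step, and HF removes silicon last.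
- Enabling feature: alkyne C2≡C3 and alkene C4=C5 stand 1,5; the alkyl group on C5 puts the cation of a 6-endo closure on the carbon that must carry oxygen; O1 is 1,3 to C5, so a three-atom O–Si–O tether can reach C5 only cis.
- Stereochemistry: C1 comes from Noyori transfer hydrogenation of the ynone, C5 is relayed from C1 by the tether, and the Z alkene comes from a lithium-free Wittig reaction.

Key step: step 10

Remark: the SMILES is read as the cis-diol, (1S,3S) in cyclohex-4-ene-1,3-diol numbering, with a (12Z) side chain.

**Route**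

Step 1
Reactants: 1 (4-bromobutyl)benzene; 2 triphenylphosphine
Product: 3 (4-phenylbutyl)triphenylphosphonium bromide
Conditions: MeCN, reflux, 36 h; Et2O trituration
Reagents that add atoms: none
Why: SN2 quaternisation of a primary bromide by the phosphine should give the Wittig salt.

Step 2
Reactants: 4 11-bromoundecan-1-ol
Product: 5 11-bromoundecanal
Conditions: TEMPO (10 mol%), PhI(OAc)2 (1.1 equiv), CH2Cl2, rt
Reagents that add atoms: none
Why: Oxoammonium-catalysed (TEMPO) oxidation should stop at the aldehyde and leave the primary bromide untouched.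

Step 3
Reactants: 3 (4-phenylbutyl)triphenylphosphonium bromide; 5 11-bromoundecanal
Product: 7 [(4Z)-15-bromopentadec-4-en-1-yl]benzene, via phosphonium ylide 6 (not isolated)
Conditions: NaN(SiMe3)2 (1.0 equiv), THF, 0 °C; then 5, −78 °C to rt
Reagents that add atoms: none
Why: Wittig olefination of a non-stabilised ylide under lithium-free conditions should give the Z alkene through the kinetically favoured cis-oxaphosphetane; olefination is far faster than alkylation of the ylide by the bromide at −78 °C.

Step 4
Reactants: 7 [(4Z)-15-bromopentadec-4-en-1-yl]benzene; 8 3-chloro-2-(chloromethyl)prop-1-ene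
Product: 10 [(4Z)-17-(chloromethyl)octadeca-4,17-dien-1-yl]benzene, via Grignard reagent 9 (not isolated)
Conditions: Mg, THF, 40 °C; then added to 8 (4 equiv), Li2CuCl4 (3 mol%), THF, −40 to 0 °C
Reagents that add atoms: none
Why: Copper-catalysed allylic substitution of a primary Grignard reagent (Kochi-type coupling); SN2 and SN2' attack give the same product, and the excess of 8 with inverse addition should hold the reaction at mono-substitution.

Step 5
Reactants: 10 [(4Z)-17-(chloromethyl)octadeca-4,17-dien-1-yl]benzene; 11 3-(trimethylsilyl)prop-2-ynal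
Product: 13 rac-(17Z)-5-methylidene-21-phenyl-1-(trimethylsilyl)henicos-17-en-1-yn-3-ol, via allylzinc chloride 12 (not isolated)
Conditions: Zn dust, LiCl, THF, rt; then 11, −78 to 0 °C; aq NH4Cl
Reagents that add atoms: none
Why: Zinc insertion into the allylic chloride and 1,2-addition of the 2-substituted allylzinc to the ynal (Barbier-type allylation, SE2' with degenerate termini) should form C1–C6; the carbinol is racemic at this stage.

Step 6
Reactants: 13 rac-(17Z)-5-methylidene-21-phenyl-1-(trimethylsilyl)henicos-17-en-1-yn-3-ol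
Product: 14 (17Z)-5-methylidene-21-phenyl-1-(trimethylsilyl)henicos-17-en-1-yn-3-one
Conditions: Dess–Martin periodinane (1.3 equiv), CH2Cl2, 0 °C to rt
Reagents that add atoms: none
Why: Dess–Martin oxidation of a propargylic alcohol runs under near-neutral conditions that should not move the 1,1-disubstituted alkene into conjugation with the ketone.

Step 7
Reactants: 14 (17Z)-5-methylidene-21-phenyl-1-(trimethylsilyl)henicos-17-en-1-yn-3-one
Product: 15 (3S,17Z)-5-methylidene-21-phenyl-1-(trimethylsilyl)henicos-17-en-1-yn-3-ol
Conditions: Ru[(S,S)-TsDPEN](p-cymene) (1 mol%), i-PrOH, rt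
Reagents that add atoms: none
Why: Noyori asymmetric transfer hydrogenation of an alkynyl ketone; the (S,S) catalyst is expected to deliver hydride to the face that gives the (S)-propargylic alcohol (alkyne as the π-group in the CH/π-organised transition state), and the base-free amido complex should spare the enolisable β,γ-unsaturated ketone.

Step 8
Reactants: 15 (3S,17Z)-5-methylidene-21-phenyl-1-(trimethylsilyl)henicos-17-en-1-yn-3-ol
Product: 16 (3S,17Z)-5-methylidene-21-phenylhenicos-17-en-1-yn-3-ol
Conditions: K2CO3 (0.2 equiv), MeOH, rt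
Reagents that add atoms: none
Why: Base-catalysed methanolysis of the alkynyl C–Si bond should free the terminal alkyne without touching the carbinol centre.

Step 9
Reactants: 16 (3S,17Z)-5-methylidene-21-phenylhenicos-17-en-1-yn-3-ol
Product: 18 di-tert-butyl{[(3S,17Z)-5-methylidene-21-phenylhenicos-17-en-1-yn-3-yl]oxy}silanol, via silyl monotriflate 17 (not isolated)
Conditions: t-Bu2Si(OTf)2 (1.3 equiv), 2,6-lutidine (3 equiv), CH2Cl2, −40 to 0 °C; then H2O, THF, 0 °C
Reagents that add atoms: di-tert-butylsilyl bis(trifluoromethanesulfonate), CC(C)(C)[Si](OS(=O)(=O)C(F)(F)F)(OS(=O)(=O)C(F)(F)F)C(C)(C)C; water, O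
Why: O-silylation by the bis-triflate should stop after one alcohol because of the two tert-butyl groups, and hydrolysis of the remaining Si–OTf bond gives the di-tert-butylsilanol ether (the established way of attaching a silanol tether to an alcohol).

Step 10
Reactants: 18 di-tert-butyl{[(3S,17Z)-5-methylidene-21-phenylhenicos-17-en-1-yn-3-yl]oxy}silanol
Product: 19 (1S,5S)-3,3-di-tert-butyl-1-[(12Z)-16-phenylhexadec-12-en-1-yl]-2,4-dioxa-3-silabicyclo[3.3.1]non-6-ene
Conditions: Ph3PAuNTf2 (3 mol%), 4 Å MS, CH2Cl2, −20 °C to rt
Reagents that add atoms: none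
Why: Proposed new method: the cationic monovalent gold complex activates the terminal alkyne C2≡C3, the 1,1-disubstituted alkene attacks C3 through its CH2 terminus C4 (6-endo-dig, closing the carbocycle and leaving a vinyl-gold at C2), and the tertiary cation at C5 (a cyclopropyl gold carbene in its bridged form) is captured by the silanol oxygen held on O1 (6-exo-trig with respect to the former C4=C5 alkene, closing the 1,3-dioxa-2-silinane), after which the silanol proton removes gold from C2. The closest known reaction types are the gold-catalysed 6-endo-dig carbocyclisation of 5-substituted 1,5-enynes terminated by a tethered hydroxyl group or by the carbonyl oxygen of a tert-butyl carbonate, and the use of di-tert-butylsilanols as tethered oxygen nucleophiles toward mercury- or iodine-activated alkenes; a silanol as terminator of an enyne cyclisation and a bridge from the propargylic oxygen are the untested elements. The new stereocentre C5 is controlled by the O–Si–O bridge, which can reach C5 only on the ring face that carries the C1 oxygen (1,3-diaxial), so (S) at C1 should dictate (S) at C5 and the cis diol. The step needs 6-endo attack of the alkene over 5-exo attack of the silanol on the alkyne, and capture at C5 over proton loss or a 1,2-hydride shift from C1 to the carbenoid C2. The alkyl group on C5 localises the charge on that carbon, a five-membered siladioxolane flanked by two tert-butyl groups is disfavoured, and a cationic phosphine–gold complex at low temperature should keep the intermediate in its cationic form.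

Step 11
Reactants: 19 (1S,5S)-3,3-di-tert-butyl-1-[(12Z)-16-phenylhexadec-12-en-1-yl]-2,4-dioxa-3-silabicyclo[3.3.1]non-6-ene
Product: 20 (1S,3S)-1-[(12Z)-16-phenylhexadec-12-en-1-yl]cyclohex-4-ene-1,3-diol (CNP0333899.1)
Conditions: HF·pyridine, pyridine, THF, 0 °C to rt
Reagents that add atoms: none
Why: Fluoride cleaves both Si–O bonds of the di-tert-butylsilylene (standard removal from a 1,3-diol) without breaking a C–O bond, so both carbinol configurations should be retained.

**Compound list**

1 | (4-bromobutyl)benzene | BrCCCCc1ccccc1 | starting material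
2 | triphenylphosphine | c1ccc(cc1)P(c1ccccc1)c1ccccc1 | starting material
3 | (4-phenylbutyl)triphenylphosphonium bromide | [Br-].c1ccc(cc1)CCCC[P+](c1ccccc1)(c1ccccc1)c1ccccc1 | intermediate
4 | 11-bromoundecan-1-ol | OCCCCCCCCCCCBr | starting material
5 | 11-bromoundecanal | O=CCCCCCCCCCCBr | intermediate
6 | (4-phenylbutylidene)triphenylphosphorane (not isolated) | c1ccc(cc1)CCCC=P(c1ccccc1)(c1ccccc1)c1ccccc1 | intermediate
7 | [(4Z)-15-bromopentadec-4-en-1-yl]benzene | BrCCCCCCCCCC/C=C\CCCc1ccccc1 | intermediate
8 | 3-chloro-2-(chloromethyl)prop-1-ene | ClCC(=C)CCl | starting material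
9 | [(11Z)-15-phenylpentadec-11-en-1-yl]magnesium bromide (not isolated) | Br[Mg]CCCCCCCCCC/C=C\CCCc1ccccc1 | intermediate
10 | [(4Z)-17-(chloromethyl)octadeca-4,17-dien-1-yl]benzene | ClCC(=C)CCCCCCCCCCC/C=C\CCCc1ccccc1 | intermediate
11 | 3-(trimethylsilyl)prop-2-ynal | C[Si](C)(C)C#CC=O | starting material
12 | [(14Z)-2-methylidene-18-phenyloctadec-14-en-1-yl]zinc chloride (not isolated) | Cl[Zn]CC(=C)CCCCCCCCCCC/C=C\CCCc1ccccc1 | intermediate
13 | rac-(17Z)-5-methylidene-21-phenyl-1-(trimethylsilyl)henicos-17-en-1-yn-3-ol | C[Si](C)(C)C#CC(O)CC(=C)CCCCCCCCCCC/C=C\CCCc1ccccc1 | intermediate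
14 | (17Z)-5-methylidene-21-phenyl-1-(trimethylsilyl)henicos-17-en-1-yn-3-one | C[Si](C)(C)C#CC(=O)CC(=C)CCCCCCCCCCC/C=C\CCCc1ccccc1 | intermediate
15 | (3S,17Z)-5-methylidene-21-phenyl-1-(trimethylsilyl)henicos-17-en-1-yn-3-ol | C[Si](C)(C)C#C[C@@H](O)CC(=C)CCCCCCCCCCC/C=C\CCCc1ccccc1 | intermediate
16 | (3S,17Z)-5-methylidene-21-phenylhenicos-17-en-1-yn-3-ol | C#C[C@@H](O)CC(=C)CCCCCCCCCCC/C=C\CCCc1ccccc1 | intermediate
17 | di-tert-butyl{[(3S,17Z)-5-methylidene-21-phenylhenicos-17-en-1-yn-3-yl]oxy}silyl trifluoromethanesulfonate (not isolated) | C#C[C@@H](O[Si](OS(=O)(=O)C(F)(F)F)(C(C)(C)C)C(C)(C)C)CC(=C)CCCCCCCCCCC/C=C\CCCc1ccccc1 | intermediate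
18 | di-tert-butyl{[(3S,17Z)-5-methylidene-21-phenylhenicos-17-en-1-yn-3-yl]oxy}silanol | C#C[C@@H](O[Si](O)(C(C)(C)C)C(C)(C)C)CC(=C)CCCCCCCCCCC/C=C\CCCc1ccccc1 | intermediate
19 | (1S,5S)-3,3-di-tert-butyl-1-[(12Z)-16-phenylhexadec-12-en-1-yl]-2,4-dioxa-3-silabicyclo[3.3.1]non-6-ene | CC(C)(C)[Si]1(C(C)(C)C)O[C@@H]2C=CC[C@@](O1)(CCCCCCCCCCC/C=C\CCCc3ccccc3)C2 | intermediate
20 | (1S,3S)-1-[(12Z)-16-phenylhexadec-12-en-1-yl]cyclohex-4-ene-1,3-diol | O[C@@H]1C=CC[C@@](O)(CCCCCCCCCCC/C=C\CCCc2ccccc2)C1 | target

**Step count and risks**

Total steps: 11. Longest linear sequence: 10 (steps 2 to 11, from 11-bromoundecan-1-ol).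

Steps most likely to fail:

1. Step 10 (proposed new method). Before the silanol oxygen closes the bridge, the C5 cation may lose a proton (diene, then loss of the silyloxy group and aromatisation), the gold carbenoid at C2 may take a 1,2-hydride shift from C1, or the silanol may add directly to the activated alkyne. The fallback uses known chemistry and gives up the tether; it sets out from 16 and comes back at 20. The alcohol is capped (TBSCl, imidazole, DMF) to give tert-butyldimethyl{[(3S,17Z)-5-methylidene-21-phenylhenicos-17-en-1-yn-3-yl]oxy}silane F1. The known gold-catalysed 6-endo-dig hydroxycyclisation of 5-substituted 1,5-enynes with water as external nucleophile (Ph3PAuNTf2, wet 1,4-dioxane, rt) should then give the cyclohexene with the tertiary alcohol as both C5 epimers: the cis compound (1S,5S)-5-[(tert-butyldimethylsilyl)oxy]-1-[(12Z)-16-phenylhexadec-12-en-1-yl]cyclohex-3-en-1-ol F2 and its trans epimer (1R,5S)-5-[(tert-butyldimethylsilyl)oxy]-1-[(12Z)-16-phenylhexadec-12-en-1-yl]cyclohex-3-en-1-ol F3. The epimers are separated by chromatography; only the diol from F2 can be bridged by t-Bu2Si(OTf)2, which serves as the proof of configuration. Bu4NF in THF converts F2 into 20. The price is the loss of stereocontrol at C5.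

2. Step 7. The 1,1-disubstituted alkene may migrate into conjugation with the ketone under the reduction conditions, and facial discrimination between the alkyne and a branched allylic chain may be incomplete. The fallback sets the carbinol centre in a C–C bond-forming step instead of a reduction; it sets out from 10 and comes back at 15, bypassing steps 5 to 7. Displacement of the allylic chloride with Bu3SnLi (from Bu3SnH and LiN(i-Pr)2, THF, −78 °C) should give tributyl[(14Z)-2-methylidene-18-phenyloctadec-14-en-1-yl]stannane F4. Keck asymmetric allylation of 11 with F4 ((S)-BINOL 20 mol%, Ti(OiPr)4 10 mol%, 4 Å MS, CH2Cl2, −20 °C; aq KF work-up) should give 15 directly. The (S) ligand is expected to give the (S) carbinol by analogy with aldehydes whose substituent outranks the allyl group.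

3. Step 4. The second allylic chloride of the product may be alkylated as well, and the Grignard reagent may homocouple. The fallback uses an electrophile with a single leaving group and a Lewis-acid allylation instead of the zinc reagent; it sets out from 9 (made from 7 as in step 4) and comes back at 13, replacing steps 4 and 5. Copper-catalysed coupling of 9 with 2-(chloromethyl)-3-(trimethylsilyl)prop-1-ene (Li2CuCl4 3 mol%, THF, −40 to 0 °C) should give trimethyl[(14Z)-2-methylidene-18-phenyloctadec-14-en-1-yl]silane F5. Hosomi–Sakurai addition of F5 to 11 (TiCl4, CH2Cl2, −78 °C) should give 13.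

Further compounds
F1 | step 10 | tert-butyldimethyl{[(3S,17Z)-5-methylidene-21-phenylhenicos-17-en-1-yn-3-yl]oxy}silane | C#C[C@@H](O[Si](C)(C)C(C)(C)C)CC(=C)CCCCCCCCCCC/C=C\CCCc1ccccc1
F2 | step 10 | (1S,5S)-5-[(tert-butyldimethylsilyl)oxy]-1-[(12Z)-16-phenylhexadec-12-en-1-yl]cyclohex-3-en-1-ol | CC(C)(C)[Si](C)(C)O[C@@H]1C=CC[C@@](O)(CCCCCCCCCCC/C=C\CCCc2ccccc2)C1
F3 | step 10 | (1R,5S)-5-[(tert-butyldimethylsilyl)oxy]-1-[(12Z)-16-phenylhexadec-12-en-1-yl]cyclohex-3-en-1-ol | CC(C)(C)[Si](C)(C)O[C@@H]1C=CC[C@](O)(CCCCCCCCCCC/C=C\CCCc2ccccc2)C1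
F4 | step 7 | tributyl[(14Z)-2-methylidene-18-phenyloctadec-14-en-1-yl]stannane | CCCC[Sn](CCCC)(CCCC)CC(=C)CCCCCCCCCCC/C=C\CCCc1ccccc1
F5 | step 4 | trimethyl[(14Z)-2-methylidene-18-phenyloctadec-14-en-1-yl]silane | C[Si](C)(C)CC(=C)CCCCCCCCCCC/C=C\CCCc1ccccc1
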